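The data were generated by integration with made-up constants; the scatter is artificial.

The constants stay hidden, and no earlier run changes the reagent charge, so reckon the order from amounts rather than rates.

- spring: left-handed substrate 0.60 M; right-handed substrate 0.60 M; reagent 1.2 M; catalyst 0.60 mM; added ligand 0.67 mM; the very flask that is asked about, followed so far
- flask: left-handed substrate 0.60 M; reagent 1.20 M; catalyst 0.60 mM; added ligand 0.67 mM; right-handed substrate 0.60 M

spring run (percent of the left-handed substrate and right-handed substrate together charged)

| time / h | left-handed product / % | left-handed substrate / % |
|---|---|---|
| 5.00 | 23 | 26 |
| 15.0 | 41 | 11 |
| 25.0 | 42 | 6 |
| 40.0 | 45 | 7 |

(readings scatter by 1.5 percentage points)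

* apparent order in reagent when 5.0% of the left-handed substrate and right-handed substrate together are converted (percent change of the rate of making left-handed product for one percent more reagent charged)
* factor on the rate of making left-handed product when 5.0% of the left-handed substrate and right-handed substrate together are converted if reagent is charged twice over

- catalyst is single-handed; left-handed substrate and right-handed substrate are mirror images of each other, charged as a racemate, each of them at the stated concentration
- the numbers in the tables scatter by 1.5 percentage points (one standard deviation)
- reactions considered so far: reagent + catalyst + left-handed substrate -> catalyst + left-handed product; reagent + catalyst + right-handed substrate -> catalyst + right-handed product; catalyst <-> dormant form; catalyst + added ligand <-> idle complex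
- no earlier run changes the charge of reagent; that part of a forecast is a guess

Each turnover of either substrate takes one reagent, and reagent stands once in each written step but in neither catalyst equilibrium. The look also comes early: the spring run already shows 23% left-handed product at 5.00 h, more than the 5.0% conversion looked at. I therefore take the catalyst as unchanged there, which leaves two amounts, [reagent] charged and reagent spent at the look. Their ratio is the spent share:

spent at the look = 0.0600 M, against 1.20 M charged

spent share = 0.0500

order, charge over what remains = 1.05

factor on doubling = 2.05

The forecast says 0.9 and 1.9, lower than my figures, on the ground of “Possible saturation or binding of reagent to catalyst”.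

The flask gives 1.1 and 2.06.

    reagent + catalyst + left-handed substrate → catalyst + left-handed product (k = 480 L² mol⁻² h⁻¹)
    reagent + catalyst + right-handed substrate → catalyst + right-handed product (k = 240 L² mol⁻² h⁻¹)
    catalyst ⇌ dormant form (K = 3.30, k = 0.0370 h⁻¹)
    catalyst + added ligand ⇌ idle complex, settled at all times (K = 1800 L mol⁻¹)

Carried to 0.800 d at this charge, the spent share scales with the conversion and gives 68.1% of the reagent charged as spent, and the flask then holds 31.9% of its charge. The passing of catalyst into dormant form, forward step alone, has a half-time of 0.781 d, far longer than the 0.0149 d at which the flask reaches the look. By 0.800 d the dormant form holds 29.5% of the catalyst charged.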